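**Retrosynthetic overview**

1. Enabling feature (heptane chain numbered C1, benzylic to the 4-hydroxyphenyl ring, to C7, benzylic to the guaiacyl ring): the oxygen on C3 is five atoms from C7 and the C5 carbinol lies between them, so C3–C7 plus O3 is a latent 2-aryl-tetrahydropyran-4-ol; the para-oxygen of the 4-hydroxy-3-methoxyphenyl ring makes this temporary benzylic C7–O3 bond hydrogenolysable.
2. Target ⇐ tri-O-benzyl 2-aryl-tetrahydropyran-4-ol by one global hydrogenolysis (three benzyl ethers and the ring C7–O3 bond; C7 returns from the aldehyde level to CH2).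
3. Pyran ⇐ Prins cyclisation of O-benzylvanillin (C7) with a C1–C6 homoallylic alcohol, which forms the C6–C7, C7–O3 and C5–O bonds and the C5 stereocentre in one operation; the cyclisation places O5 cis to the C3 side chain (3,5-anti), so C5 is then inverted (Mitsunobu) to the 3,5-syn series.
4. Homoallylic alcohol ⇐ chelation-controlled allylation (C3–C4 bond, sets C3) of an α-benzyloxy aldehyde made from O-benzyl-L-tyrosine (C2 from the chiral pool).
5. Ring order: both benzene rings are bought; the only ring formed is the tetrahydropyran (step 6), and it is opened again in step 9.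

Key step: step 6

Remark: O-benzyl-L-tyrosine and 4-(benzyloxy)-3-methoxybenzaldehyde are taken as catalogue compounds; the chain locants C1–C7 of the target are used for all intermediates.

**Route**

Step 1
Reactants: 1 O-benzyl-L-tyrosine
Product: 2 (S)-3-[4-(benzyloxy)phenyl]-2-hydroxypropanoic acid
Conditions: NaNO2, 1 M aq. H2SO4, 1,4-dioxane, 0 °C → rt
Reagents that add atoms: water, O
Why: Diazotisation of the α-amino acid (hydroxy-dediazoniation) should proceed with net retention through the α-lactone formed by carboxylate participation, so the (S)-centre of tyrosine becomes C2 of the target unchanged.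

Step 2
Reactants: 2 (S)-3-[4-(benzyloxy)phenyl]-2-hydroxypropanoic acid
Product: 3 methyl (S)-3-[4-(benzyloxy)phenyl]-2-hydroxypropanoate
Conditions: MeOH, H2SO4 (cat.), reflux
Reagents that add atoms: methanol, CO
Why: Fischer esterification under acid catalysis should leave the α-stereocentre untouched and gives the ester needed for a controlled reduction.

Step 3
Reactants: 3 methyl (S)-3-[4-(benzyloxy)phenyl]-2-hydroxypropanoate
Product: 4 methyl (S)-2-(benzyloxy)-3-[4-(benzyloxy)phenyl]propanoate
Conditions: BnBr, Ag2O, Et2O, rt, dark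
Reagents that add atoms: benzyl bromide, BrCc1ccccc1
Why: Silver(I) oxide-promoted Williamson etherification benzylates the secondary hydroxyl without a strong base, so the α-centre is not enolised, and the benzyl ether is the chelating group needed in step 5.

Step 4
Reactants: 4 methyl (S)-2-(benzyloxy)-3-[4-(benzyloxy)phenyl]propanoate
Product: 5 (S)-2-(benzyloxy)-3-[4-(benzyloxy)phenyl]propanal
Conditions: DIBAL-H, CH2Cl2, −78 °C; MeOH, then aq. Rochelle salt
Reagents that add atoms: none
Why: DIBAL-H reduction of an α-alkoxy ester at −78 °C should stop at the chelated tetrahedral aluminium hemiacetal, which releases the aldehyde only on work-up; the configurationally labile aldehyde is used crude.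

Step 5
Reactants: 5 (S)-2-(benzyloxy)-3-[4-(benzyloxy)phenyl]propanal
Product: 6 (2S,3S)-2-(benzyloxy)-1-[4-(benzyloxy)phenyl]hex-5-en-3-ol
Conditions: MgBr2·OEt2, CH2Cl2, −78 °C; allylSnBu3, −78 → −20 °C
Reagents that add atoms: allyltributylstannane, C=CC[Sn](CCCC)(CCCC)CCCC
Why: Chelation-controlled allylstannane addition (Keck allylation, Cram-chelate model): magnesium bridges the aldehyde oxygen and the α-benzyloxy oxygen and the allyl group adds to the face opposite the CH2Ar substituent, which should set C3 as (S), 2,3-syn.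

Step 6
Reactants: 6 (2S,3S)-2-(benzyloxy)-1-[4-(benzyloxy)phenyl]hex-5-en-3-ol; 7 4-(benzyloxy)-3-methoxybenzaldehyde (O-benzylvanillin)
Product: 9 (2R,4R,6S)-2-[4-(benzyloxy)-3-methoxyphenyl]-6-{(1S)-1-(benzyloxy)-2-[4-(benzyloxy)phenyl]ethyl}tetrahydro-2H-pyran-4-ol (2,4,6-all-cis), via trifluoroacetate ester 8 (not isolated)
Conditions: CF3CO2H (excess), CH2Cl2, 0 °C → rt; then K2CO3, MeOH, rt
Reagents that add atoms: trifluoroacetic acid, OC(=O)C(F)(F)F
Why: Acid-promoted condensation of 6 with 7 gives the (E)-oxocarbenium ion O3=C7 conjugated to the aryl ring, whose C7 is attacked by the terminal alkene carbon C6 through a chair transition state, and the resulting tetrahydropyran-4-yl cation at C5 is captured by trifluoroacetate, the ester being methanolysed in the same flask. The closest known reaction type is the trifluoroacetic acid-mediated Prins cyclisation of homoallylic alcohols with aromatic aldehydes to all-cis 2,6-disubstituted tetrahydropyran-4-ols. The tetrahydropyran closes in the 6-endo-trig mode (C6 to C7, with both the C=O+ and the C=C bond inside the ring). C7 is set by the existing C3 centre, since the aryl group and the C3 side chain both sit equatorial in the chair (2,6-cis), and C5 is set by equatorial capture of the delocalised cation, which places O5 cis to both substituents. The step needs six-membered closure rather than 5-exo closure (secured because only attack by the terminal carbon gives a secondary cation) and suppression of 2-oxonia-Cope side-chain exchange (secured by aryl conjugation of the first oxocarbenium ion and by the inductively destabilising α-benzyloxy group at C2 on the rearranged one). The C7 configuration is irrelevant because it is erased in step 9, and C5, formed 3,5-anti, is inverted in step 7.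

Step 7
Reactants: 9 (2R,4R,6S)-2-[4-(benzyloxy)-3-methoxyphenyl]-6-{(1S)-1-(benzyloxy)-2-[4-(benzyloxy)phenyl]ethyl}tetrahydro-2H-pyran-4-ol
Product: 10 (2R,4S,6S)-2-[4-(benzyloxy)-3-methoxyphenyl]-6-{(1S)-1-(benzyloxy)-2-[4-(benzyloxy)phenyl]ethyl}tetrahydro-2H-pyran-4-yl 4-nitrobenzoate
Conditions: 4-O2NC6H4CO2H, PPh3, DIAD, toluene, 0 °C → rt
Reagents that add atoms: 4-nitrobenzoic acid, OC(=O)c1ccc(cc1)[N+](=O)[O-]
Why: Mitsunobu reaction: the equatorial alkoxyphosphonium at C5 should be displaced by 4-nitrobenzoate in an SN2 step from the axial direction, which inverts C5 to the configuration of the target (O5 trans to the C3 side chain on the ring, 3,5-syn in the chain).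

Step 8
Reactants: 10 (2R,4S,6S)-2-[4-(benzyloxy)-3-methoxyphenyl]-6-{(1S)-1-(benzyloxy)-2-[4-(benzyloxy)phenyl]ethyl}tetrahydro-2H-pyran-4-yl 4-nitrobenzoate
Product: 11 (2R,4S,6S)-2-[4-(benzyloxy)-3-methoxyphenyl]-6-{(1S)-1-(benzyloxy)-2-[4-(benzyloxy)phenyl]ethyl}tetrahydro-2H-pyran-4-ol (4-hydroxyl trans to the 2- and 6-substituents)
Conditions: K2CO3, MeOH/THF, rt
Reagents that add atoms: none
Why: Carbonate-catalysed transesterification removes the electron-poor aryl ester by acyl–oxygen cleavage, so C5 keeps its configuration and the benzyl ethers are untouched.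

Step 9
Reactants: 11 (2R,4S,6S)-2-[4-(benzyloxy)-3-methoxyphenyl]-6-{(1S)-1-(benzyloxy)-2-[4-(benzyloxy)phenyl]ethyl}tetrahydro-2H-pyran-4-ol
Product: 12 (2S,3S,5S)-1-(4-hydroxyphenyl)-7-(4-hydroxy-3-methoxyphenyl)heptane-2,3,5-triol (target)
Conditions: H2 (3–4 bar), Pd(OH)2/C, EtOH, AcOH, rt → 40 °C
Reagents that add atoms: none
Why: Palladium-catalysed hydrogenolysis should remove the three O-benzyl groups and then cleave the cyclic benzylic C7–O3 bond, which is activated by the freed para-hydroxyl as in 2-aryl-tetrahydrofuran lignans; C7 becomes CH2, and C2, C3 and C5 are not benzylic and keep their configuration.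

**Compound list**

1 | O-benzyl-L-tyrosine | N[C@@H](Cc1ccc(OCc2ccccc2)cc1)C(=O)O | starting material
2 | (S)-3-[4-(benzyloxy)phenyl]-2-hydroxypropanoic acid | O[C@@H](Cc1ccc(OCc2ccccc2)cc1)C(=O)O | intermediate
3 | methyl (S)-3-[4-(benzyloxy)phenyl]-2-hydroxypropanoate | COC(=O)[C@@H](O)Cc1ccc(OCc2ccccc2)cc1 | intermediate
4 | methyl (S)-2-(benzyloxy)-3-[4-(benzyloxy)phenyl]propanoate | COC(=O)[C@@H](OCc1ccccc1)Cc1ccc(OCc2ccccc2)cc1 | intermediate
5 | (S)-2-(benzyloxy)-3-[4-(benzyloxy)phenyl]propanal | O=C[C@@H](OCc1ccccc1)Cc1ccc(OCc2ccccc2)cc1 | intermediate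
6 | (2S,3S)-2-(benzyloxy)-1-[4-(benzyloxy)phenyl]hex-5-en-3-ol | C=CC[C@H](O)[C@@H](OCc1ccccc1)Cc1ccc(OCc2ccccc2)cc1 | intermediate
7 | 4-(benzyloxy)-3-methoxybenzaldehyde | COc1cc(C=O)ccc1OCc1ccccc1 | starting material
8 | (2R,4R,6S)-2-[4-(benzyloxy)-3-methoxyphenyl]-6-{(1S)-1-(benzyloxy)-2-[4-(benzyloxy)phenyl]ethyl}tetrahydro-2H-pyran-4-yl trifluoroacetate | O=C(O[C@@H]1C[C@H](c2ccc(OCc3ccccc3)c(OC)c2)O[C@@H](C1)[C@@H](OCc1ccccc1)Cc1ccc(OCc2ccccc2)cc1)C(F)(F)F | intermediate
9 | (2R,4R,6S)-2-[4-(benzyloxy)-3-methoxyphenyl]-6-{(1S)-1-(benzyloxy)-2-[4-(benzyloxy)phenyl]ethyl}tetrahydro-2H-pyran-4-ol | O[C@@H]1C[C@H](c2ccc(OCc3ccccc3)c(OC)c2)O[C@@H](C1)[C@@H](OCc1ccccc1)Cc1ccc(OCc2ccccc2)cc1 | intermediate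
10 | (2R,4S,6S)-2-[4-(benzyloxy)-3-methoxyphenyl]-6-{(1S)-1-(benzyloxy)-2-[4-(benzyloxy)phenyl]ethyl}tetrahydro-2H-pyran-4-yl 4-nitrobenzoate | O=C(O[C@H]1C[C@H](c2ccc(OCc3ccccc3)c(OC)c2)O[C@@H](C1)[C@@H](OCc1ccccc1)Cc1ccc(OCc2ccccc2)cc1)c1ccc(cc1)[N+](=O)[O-] | intermediate
11 | (2R,4S,6S)-2-[4-(benzyloxy)-3-methoxyphenyl]-6-{(1S)-1-(benzyloxy)-2-[4-(benzyloxy)phenyl]ethyl}tetrahydro-2H-pyran-4-ol | O[C@H]1C[C@H](c2ccc(OCc3ccccc3)c(OC)c2)O[C@@H](C1)[C@@H](OCc1ccccc1)Cc1ccc(OCc2ccccc2)cc1 | intermediate
12 | (2S,3S,5S)-1-(4-hydroxyphenyl)-7-(4-hydroxy-3-methoxyphenyl)heptane-2,3,5-triol | COc1cc(CC[C@H](O)C[C@H](O)[C@@H](O)Cc2ccc(O)cc2)ccc1O | target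

**Step count and risks**

Total step count: 9. Longest linear sequence: 9 steps (1 → 12); aldehyde 7 is bought.

Steps most likely to fail:

Step 6 (Prins cyclisation). The donor-stabilised aryl oxocarbenium ion may cyclise slowly. That would let 2-oxonia-Cope side-chain exchange compete, or acid-induced re-ionisation of the benzylic C7–O3 bond with oligomerisation, or loss of the aryl benzyl ether. The fallback sets out from 6, makes the C6–C7 bond by copper-catalysed opening of a terminal epoxide with a benzylic Grignard reagent, and returns to the route at 12. Compound 6 would be converted (Boc2O, DMAP, MeCN) into the tert-butyl carbonate F1. Bartlett–Smith iodocarbonate cyclisation (IBr, toluene, −85 °C) should give the cis iodomethyl cyclic carbonate F2, which sets C5 syn to C3 directly. K2CO3 in MeOH should then give the epoxy alcohol F3. Commercial 4-(benzyloxy)-3-methoxybenzyl alcohol would be converted (SOCl2) into the benzylic chloride F4 and this (Mg, THF, 0 °C) into the benzylic Grignard reagent F5. With catalytic CuI (THF, −40 → 0 °C), F5 should open F3 at C6 to give the tri-O-benzyl 3,5-diol F6. Hydrogenolysis of F6 (H2, Pd/C, EtOH) would give 12. This is one step longer than steps 6–9 and needs no inversion.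

Step 9 (hydrogenolytic ring opening). Hydrogenolysis may stop after loss of the benzyl ethers and leave the cyclic benzylic ether intact, or forcing conditions may begin to saturate the phenol rings. The fallback sets out from 11 and returns at 12. Neutral hydrogenolysis (H2, Pd/C, EtOAc/MeOH) would give the debenzylated pyran tetrol F7. Ionic hydrogenation (Et3SiH, CF3CO2H, CH2Cl2, 0 °C; then K2CO3, MeOH to cleave any trifluoroacetates) should open the ring: protonation of the ring oxygen, ionisation to the para-hydroxybenzylic cation and hydride transfer from the silane give 12.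

Step 7 (Mitsunobu inversion). Elimination of the alkoxyphosphonium ion to a dihydropyran, or acyl transfer with retention, may compete with SN2 displacement. The fallback sets out from 9 and returns at 11, so step 8 is not needed. Oxidation (Dess–Martin periodinane, NaHCO3, CH2Cl2) would give the pyran-4-one F8. Reduction with L-Selectride (THF, −78 °C) should deliver hydride from the equatorial direction, as for other 2,6-cis-tetrahydropyran-4-ones, and give the axial alcohol 11.

**Further compounds**

F1 | step 6 | tert-butyl (2S,3S)-2-(benzyloxy)-1-[4-(benzyloxy)phenyl]hex-5-en-3-yl carbonate | C=CC[C@H](OC(=O)OC(C)(C)C)[C@@H](OCc1ccccc1)Cc1ccc(OCc2ccccc2)cc1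
F2 | step 6 | (4S,6R)-4-{(1S)-1-(benzyloxy)-2-[4-(benzyloxy)phenyl]ethyl}-6-(iodomethyl)-1,3-dioxan-2-one | IC[C@H]1C[C@@H]([C@@H](OCc2ccccc2)Cc2ccc(OCc3ccccc3)cc2)OC(=O)O1
F3 | step 6 | (2S,3S)-3-(benzyloxy)-4-[4-(benzyloxy)phenyl]-1-[(2R)-oxiran-2-yl]butan-2-ol | C1O[C@@H]1C[C@H](O)[C@@H](OCc1ccccc1)Cc1ccc(OCc2ccccc2)cc1
F4 | step 6 | 1-(benzyloxy)-4-(chloromethyl)-2-methoxybenzene | COc1cc(CCl)ccc1OCc1ccccc1
F5 | step 6 | [4-(benzyloxy)-3-methoxybenzyl]magnesium chloride | COc1cc(C[Mg]Cl)ccc1OCc1ccccc1
F6 | step 6 | (2S,3S,5S)-2-(benzyloxy)-7-[4-(benzyloxy)-3-methoxyphenyl]-1-[4-(benzyloxy)phenyl]heptane-3,5-diol | COc1cc(CC[C@H](O)C[C@H](O)[C@@H](OCc2ccccc2)Cc2ccc(OCc3ccccc3)cc2)ccc1OCc1ccccc1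
F7 | step 9 | (2R,4S,6S)-2-(4-hydroxy-3-methoxyphenyl)-6-[(1S)-1-hydroxy-2-(4-hydroxyphenyl)ethyl]tetrahydro-2H-pyran-4-ol | O[C@H]1C[C@H](c2ccc(O)c(OC)c2)O[C@@H](C1)[C@@H](O)Cc1ccc(O)cc1
F8 | step 7 | (2R,6S)-2-[4-(benzyloxy)-3-methoxyphenyl]-6-{(1S)-1-(benzyloxy)-2-[4-(benzyloxy)phenyl]ethyl}tetrahydro-4H-pyran-4-one | O=C1C[C@H](c2ccc(OCc3ccccc3)c(OC)c2)O[C@@H](C1)[C@@H](OCc1ccccc1)Cc1ccc(OCc2ccccc2)cc1
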